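**Plan**

1. Retrosynthesis: the 9''-acetate, the benzyl ether and the silyl ethers are taken off first. Ring A is then cut at C8a–C8, C7–C8, C5–C6 and C4a–C5, which leaves a 6-aryl-2-(diazoacetyl)-4-pyranone and an O-silyl ynol ether.
2. Enabling feature: ring A is a benzene with oxygen on C5, C7 and C8a (the ring oxygen O1) and hydrogen on C6 and C8, fused to the pyranone along C4a–C8a. A ketene on the pyranone supplies C8a, C8, C5 and C4a; the ynol ether supplies C6 and C7 with its oxygen.
3. The pyranone (ring C) is opened at O1 and at the Claisen bonds C3–C4 and C4a–C8a, back to an aryl methyl ketone, ethyl acetate and diethyl oxalate. The side chain is cut at C7''–C8'' (aldol) and at the ether bond of an aryloxyacetic acid.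
4. Forward order: side chain on ring B (steps 1–8), ring C (steps 9–12), diazo ketone (step 13), ring A last (step 15), then desilylation, enzymatic acetylation and hydrogenolysis.
5. Stereochemistry: C8'' comes from an (R)-4-benzyloxazolidinone-controlled syn aldol. C7'' is formed as the threo epimer and inverted by a Mitsunobu displacement to the erythro (7''R,8''S) pair, which no later step touches.

Key step: step 15

Remark: flavone atoms carry plain locants, ring B primed and the arylglycerol unit double-primed locants; the target is read as the erythro (7''R,8''S) isomer.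
Remark: (triisopropylsiloxy)acetylene is not assumed to be a catalogue reagent and is therefore made in step 14.
Abbreviation: ArB = 4-({(1R,2S)-1-[4-(benzyloxy)-3-methoxyphenyl]-1,3-bis[(tert-butyldimethylsilyl)oxy]propan-2-yl}oxy)-3,5-dimethoxyphenyl.

**Route**

Step 1
Reactants: 1 4-bromo-2,6-dimethoxyphenol; 2 bromoacetic acid
Product: 3 (4-bromo-2,6-dimethoxyphenoxy)acetic acid
Conditions: NaH (2.2 equiv), THF/DMF, 0 → 60 °C; aq. HCl work-up
Reagents that add atoms: none
Why: Williamson ether synthesis: the sodium phenoxide displaces bromide from sodium bromoacetate in an SN2 reaction at an unhindered primary carbon, which tolerates the two ortho methoxy groups.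

Step 2
Reactants: 3 (4-bromo-2,6-dimethoxyphenoxy)acetic acid; 4 (R)-4-benzyloxazolidin-2-one
Product: 6 (4R)-4-benzyl-3-[(4-bromo-2,6-dimethoxyphenoxy)acetyl]oxazolidin-2-one, via mixed pivalic anhydride 5 (not isolated)
Conditions: PivCl, Et3N, THF, −20 °C; then 4, LiCl, −20 °C → rt
Reagents that add atoms: none
Why: N-acylation of the oxazolidinone by the mixed anhydride under LiCl/Et3N activation, the nucleophile attacking the less hindered aryloxyacetyl carbonyl and not the pivaloyl one.

Step 3
Reactants: 6 (4R)-4-benzyl-3-[(4-bromo-2,6-dimethoxyphenoxy)acetyl]oxazolidin-2-one; 7 4-(benzyloxy)-3-methoxybenzaldehyde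
Product: 9 (4R)-4-benzyl-3-[(2R,3S)-3-[4-(benzyloxy)-3-methoxyphenyl]-2-(4-bromo-2,6-dimethoxyphenoxy)-3-hydroxypropanoyl]oxazolidin-2-one, via dibutylboron enolate 8 (not isolated)
Conditions: Bu2BOTf, i-Pr2NEt, CH2Cl2, 0 °C; then 7, −78 → 0 °C; pH 7 buffer, MeOH, H2O2
Reagents that add atoms: none
Why: Evans syn aldol reaction: the (Z)-dibutylboron enolate adds to the aldehyde through a chair Zimmerman–Traxler transition state on the face left open by the (R)-benzyl group, which sets the aryloxy-bearing carbon (the later C8'') in its final sense and the carbinol carbon (the later C7'') as the threo epimer that step 6 inverts.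

Step 4
Reactants: 9 threo aldol adduct
Product: 10 (1S,2S)-1-[4-(benzyloxy)-3-methoxyphenyl]-2-(4-bromo-2,6-dimethoxyphenoxy)propane-1,3-diol
Conditions: LiBH4, MeOH (1 equiv), THF, 0 °C
Reagents that add atoms: none
Why: Reductive cleavage of the imide by borohydride should free the primary alcohol and the recoverable auxiliary without touching either stereocentre, the aryl bromide or the benzyl ether; the aryloxy carbon changes descriptor from R to S only because the substituent priorities change.

Step 5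
Reactants: 10 threo diol
Product: 11 (1S,2S)-1-[4-(benzyloxy)-3-methoxyphenyl]-2-(4-bromo-2,6-dimethoxyphenoxy)-3-[(tert-butyldimethylsilyl)oxy]propan-1-ol
Conditions: TBSCl, imidazole, CH2Cl2, 0 °C
Reagents that add atoms: tert-butyldimethylsilyl chloride, CC(C)(C)[Si](C)(C)Cl
Why: Silylation should be selective for the unhindered primary hydroxyl over the benzylic secondary one flanked by the bulky aryloxy group.

Step 6
Reactants: 11 threo 9''-O-silyl alcohol
Product: 12 (1R,2S)-1-[4-(benzyloxy)-3-methoxyphenyl]-2-(4-bromo-2,6-dimethoxyphenoxy)-3-[(tert-butyldimethylsilyl)oxy]propyl 4-nitrobenzoate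
Conditions: 4-nitrobenzoic acid, PPh3, DIAD, toluene, −20 °C → rt
Reagents that add atoms: 4-nitrobenzoic acid, OC(=O)c1ccc(cc1)[N+](=O)[O-]
Why: Mitsunobu esterification: the carboxylate displaces the alkoxyphosphonium group in an SN2 reaction with inversion at C7'' (1S to 1R), which converts the threo into the erythro series; the carbinol has no acidic neighbouring hydrogen, and the unpolar solvent and low temperature disfavour ionisation of the electron-rich benzylic centre.

Step 7
Reactants: 12 erythro 4-nitrobenzoate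
Product: 13 (1R,2S)-1-[4-(benzyloxy)-3-methoxyphenyl]-2-(4-bromo-2,6-dimethoxyphenoxy)-3-[(tert-butyldimethylsilyl)oxy]propan-1-ol
Conditions: K2CO3 (cat.), MeOH/THF, 0 °C → rt
Reagents that add atoms: none
Why: Base-catalysed transesterification removes the activated 4-nitrobenzoate without touching the stereocentres; a silyl shift between the two oxygens would be harmless because step 8 silylates whichever hydroxyl is free.

Step 8
Reactants: 13 erythro 9''-O-silyl alcohol
Product: 14 ArB bromide, (1R,2S)-1-[4-(benzyloxy)-3-methoxyphenyl]-2-(4-bromo-2,6-dimethoxyphenoxy)-1,3-bis[(tert-butyldimethylsilyl)oxy]propane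
Conditions: TBSOTf, 2,6-lutidine, CH2Cl2, −78 → 0 °C
Reagents that add atoms: tert-butyldimethylsilyl triflate, CC(C)(C)[Si](C)(C)OS(=O)(=O)C(F)(F)F
Why: The silyl triflate with a hindered pyridine base silylates the crowded benzylic hydroxyl, giving a diol protection that withstands organolithium, enolate and hydroxide conditions and falls in one fluoride step later.

Step 9
Reactants: 14 ArB bromide
Product: 16 1-ArB-ethan-1-one, via aryllithium 15 (not isolated)
Conditions: n-BuLi, THF, −78 °C; then MeC(O)N(OMe)Me, −78 → 0 °C; aq. NH4Cl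
Reagents that add atoms: N-methoxy-N-methylacetamide, CC(=O)N(C)OC
Why: Bromine–lithium exchange is faster than any deprotonation at −78 °C, and the aryllithium adds once to the Weinreb amide, whose chelated tetrahedral adduct releases the methyl ketone only on work-up.

Step 10
Reactants: 16 1-ArB-ethan-1-one
Product: 17 1-ArB-butane-1,3-dione
Conditions: NaH (3 equiv), EtOAc (excess), THF, 0 °C → reflux; AcOH quench
Reagents that add atoms: ethyl acetate, CCOC(C)=O
Why: Crossed Claisen condensation of the ketone enolate with ethyl acetate, driven to completion by deprotonation of the 1,3-diketone that is formed.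

Step 11
Reactants: 17 1-ArB-butane-1,3-dione; 18 diethyl oxalate
Product: 20 ethyl 6-ArB-4-oxo-4H-pyran-2-carboxylate, via triketo ester 19 (not isolated)
Conditions: LiN(i-Pr)2 (2.2 equiv), THF, −78 → −20 °C; 18, −78 → 0 °C; AcOH quench; then PPh3, CCl4, Et3N, MeCN, rt
Reagents that add atoms: none
Why: Claisen acylation of the diketone dianion at its terminal carbon by diethyl oxalate gives the 1,3,5-tricarbonyl chain, and Appel-type activation of an enol under amine buffering closes the 4-pyranone (ring C) by attack of the distal enol oxygen with loss of the activated oxygen, so that no protic acid meets the benzylic silyl ether.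

Step 12
Reactants: 20 ethyl 6-ArB-4-oxo-4H-pyran-2-carboxylate
Product: 21 6-ArB-4-oxo-4H-pyran-2-carboxylic acid
Conditions: LiOH (1.2 equiv), THF/H2O, 0 °C; 1 M HCl to pH 3, 0 °C
Reagents that add atoms: lithium hydroxide, [Li+].[OH-]
Why: Saponification of the electron-poor heteroaryl ester is fast at 0 °C with a small excess of hydroxide, conditions under which the pyranone ring and the silyl ethers should persist.

Step 13
Reactants: 21 6-ArB-4-oxo-4H-pyran-2-carboxylic acid
Product: 23 2-(diazoacetyl)-6-ArB-4H-pyran-4-one, via acid chloride 22 (not isolated)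
Conditions: Me2C=C(Cl)NMe2, CH2Cl2, 0 °C; then CH2N2 (3 equiv), Et2O, 0 °C
Reagents that add atoms: diazomethane, C=[N+]=[N-]
Why: The α-chloroenamine converts the acid into its chloride without releasing HCl, and acylation of diazomethane (first stage of the Arndt–Eistert sequence) gives the diazo ketone, a second equivalent of diazomethane taking up the hydrogen chloride.

Step 14
Reactants: 24 3-phenylisoxazole
Product: 26 (triisopropylsiloxy)acetylene, via lithium ethynolate 25 (not isolated)
Conditions: n-BuLi, THF, −78 → −20 °C; then TIPSOTf, −78 → 0 °C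
Reagents that add atoms: triisopropylsilyl triflate, CC(C)[Si](C(C)C)(C(C)C)OS(=O)(=O)C(F)(F)F
Why: Lithiation at C5 of a 3-substituted isoxazole triggers fragmentation to benzonitrile and lithium ethynolate, and the bulky silyl triflate silylates the ynolate on oxygen (ynolate O-silylation) to give the thermally stable silyl ynol ether.

Step 15
Reactants: 23 2-(diazoacetyl)-6-ArB-4H-pyran-4-one; 26 (triisopropylsiloxy)acetylene
Product: 29 2-ArB-5-hydroxy-7-[(triisopropylsilyl)oxy]-4H-chromen-4-one, via pyranonylketene 27 (not isolated), via siloxycyclobutenone 28 (not isolated)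
Conditions: 26 (2 equiv), hν (365 nm LEDs), ClCH2CH2Cl, 20 °C; then 80 °C
Reagents that add atoms: none
Why: Proposed new method: excitation of the diazo ketone expels N2 and Wolff rearrangement moves pyranone C2 (future C8a) onto the carbene carbon (future C8) to give ketene 27, whose carbonyl carbon (future C5) is attacked by the nucleophilic CH terminus of the ynol ether (C6) while the siloxy carbon (C7) bonds to C8, giving cyclobutenone 28, which on warming opens by a four-electron process to a dienylketene that closes onto pyranone C3 (future C4a) and enolises. The closest known reaction is the photochemical diazo ketone variant of the Danheiser benzannulation, established for aryl, heteroaryl and alkenyl diazo ketones with siloxyalkynes but not for a 4-pyranone as the vinyl component. Ring A is closed by a thermal six-electron disrotatory electrocyclisation that forms C4a–C5, followed by tautomerisation to the phenol; no stereocentre is created and the two side-chain centres are remote spectators. The step needs regioselective ketene–alkyne union, secured by the polarisation of the O-silyl ynol ether, and a single cyclisation terminus, secured because C3 is the only free position beside the ketene-bearing carbon. Chemoselectivity for the diazo chromophore over the pyranone is sought by long-wavelength irradiation, and the new C5 hydroxyl, hydrogen-bonded to the C4 carbonyl, should be a poor nucleophile toward residual ketene.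

Step 16
Reactants: 29 2-ArB-5-hydroxy-7-[(triisopropylsilyl)oxy]-4H-chromen-4-one
Product: 30 2-[4-({(1R,2S)-1-[4-(benzyloxy)-3-methoxyphenyl]-1,3-dihydroxypropan-2-yl}oxy)-3,5-dimethoxyphenyl]-5,7-dihydroxy-4H-chromen-4-one
Conditions: TBAF (4 equiv), AcOH (4 equiv), THF, 0 → 40 °C
Reagents that add atoms: none
Why: Fluoride cleaves the aryl silyl ether and both alkyl silyl ethers in one operation, the acetic acid buffer keeping the medium near neutral so that the β-aryl ether side chain and the flavone are not exposed to strong base.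

Step 17
Reactants: 30 tetrol with 4''-O-benzyl ether
Product: 31 (2S,3R)-3-[4-(benzyloxy)-3-methoxyphenyl]-2-[4-(5,7-dihydroxy-4-oxo-4H-chromen-2-yl)-2,6-dimethoxyphenoxy]-3-hydroxypropyl acetate
Conditions: Candida antarctica lipase B (immobilised), vinyl acetate, THF, 40 °C
Reagents that add atoms: vinyl acetate, CC(=O)OC=C
Why: Lipase-catalysed transesterification with an enol ester is irreversible and selective for the primary hydroxyl, leaving the secondary benzylic hydroxyl and the phenols (C5 hydrogen-bonded, C7 acidic) unacylated.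

Step 18
Reactants: 31 9''-acetate with 4''-O-benzyl ether
Product: 32 (2S,3R)-2-[4-(5,7-dihydroxy-4-oxo-4H-chromen-2-yl)-2,6-dimethoxyphenoxy]-3-hydroxy-3-(4-hydroxy-3-methoxyphenyl)propyl acetate (target, 7''R,8''S)
Conditions: H2 (1 atm), Pd/C, EtOAc, rt
Reagents that add atoms: none
Why: Hydrogenolysis of the benzyl aryl ether over Pd/C under neutral conditions, stopped after one equivalent of hydrogen, should spare the benzylic alcohol, the acetate and the flavone double bond.

**Compound list**

1 | 4-bromo-2,6-dimethoxyphenol | COc1cc(Br)cc(OC)c1O | starting material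
2 | bromoacetic acid | OC(=O)CBr | starting material
3 | (4-bromo-2,6-dimethoxyphenoxy)acetic acid | COc1cc(Br)cc(OC)c1OCC(=O)O | intermediate
4 | (R)-4-benzyloxazolidin-2-one | O=C1N[C@H](Cc2ccccc2)CO1 | starting material
5 | (4-bromo-2,6-dimethoxyphenoxy)acetic pivalic anhydride | COc1cc(Br)cc(OC)c1OCC(=O)OC(=O)C(C)(C)C | intermediate
6 | (4R)-4-benzyl-3-[(4-bromo-2,6-dimethoxyphenoxy)acetyl]oxazolidin-2-one | COc1cc(Br)cc(OC)c1OCC(=O)N1[C@H](Cc2ccccc2)COC1=O | intermediate
7 | 4-(benzyloxy)-3-methoxybenzaldehyde | COc1cc(C=O)ccc1OCc1ccccc1 | starting material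
8 | dibutylboron (Z)-enolate of 6 | CCCCB(CCCC)O/C(=C\Oc1c(OC)cc(Br)cc1OC)N1[C@H](Cc2ccccc2)COC1=O | intermediate
9 | (4R)-4-benzyl-3-[(2R,3S)-3-[4-(benzyloxy)-3-methoxyphenyl]-2-(4-bromo-2,6-dimethoxyphenoxy)-3-hydroxypropanoyl]oxazolidin-2-one | COc1cc([C@H](O)[C@H](C(=O)N2[C@H](Cc3ccccc3)COC2=O)Oc2c(OC)cc(Br)cc2OC)ccc1OCc1ccccc1 | intermediate
10 | (1S,2S)-1-[4-(benzyloxy)-3-methoxyphenyl]-2-(4-bromo-2,6-dimethoxyphenoxy)propane-1,3-diol | COc1cc([C@H](O)[C@H](CO)Oc2c(OC)cc(Br)cc2OC)ccc1OCc1ccccc1 | intermediate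
11 | (1S,2S)-1-[4-(benzyloxy)-3-methoxyphenyl]-2-(4-bromo-2,6-dimethoxyphenoxy)-3-[(tert-butyldimethylsilyl)oxy]propan-1-ol | COc1cc([C@H](O)[C@H](CO[Si](C)(C)C(C)(C)C)Oc2c(OC)cc(Br)cc2OC)ccc1OCc1ccccc1 | intermediate
12 | (1R,2S)-1-[4-(benzyloxy)-3-methoxyphenyl]-2-(4-bromo-2,6-dimethoxyphenoxy)-3-[(tert-butyldimethylsilyl)oxy]propyl 4-nitrobenzoate | COc1cc([C@@H](OC(=O)c3ccc([N+](=O)[O-])cc3)[C@H](CO[Si](C)(C)C(C)(C)C)Oc2c(OC)cc(Br)cc2OC)ccc1OCc1ccccc1 | intermediate
13 | (1R,2S)-1-[4-(benzyloxy)-3-methoxyphenyl]-2-(4-bromo-2,6-dimethoxyphenoxy)-3-[(tert-butyldimethylsilyl)oxy]propan-1-ol | COc1cc([C@@H](O)[C@H](CO[Si](C)(C)C(C)(C)C)Oc2c(OC)cc(Br)cc2OC)ccc1OCc1ccccc1 | intermediate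
14 | ArB bromide, (1R,2S)-1-[4-(benzyloxy)-3-methoxyphenyl]-2-(4-bromo-2,6-dimethoxyphenoxy)-1,3-bis[(tert-butyldimethylsilyl)oxy]propane | COc1cc([C@@H](O[Si](C)(C)C(C)(C)C)[C@H](CO[Si](C)(C)C(C)(C)C)Oc2c(OC)cc(Br)cc2OC)ccc1OCc1ccccc1 | intermediate
15 | ArB lithium | COc1cc([C@@H](O[Si](C)(C)C(C)(C)C)[C@H](CO[Si](C)(C)C(C)(C)C)Oc2c(OC)cc([Li])cc2OC)ccc1OCc1ccccc1 | intermediate
16 | 1-ArB-ethan-1-one | COc1cc([C@@H](O[Si](C)(C)C(C)(C)C)[C@H](CO[Si](C)(C)C(C)(C)C)Oc2c(OC)cc(C(C)=O)cc2OC)ccc1OCc1ccccc1 | intermediate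
17 | 1-ArB-butane-1,3-dione | COc1cc([C@@H](O[Si](C)(C)C(C)(C)C)[C@H](CO[Si](C)(C)C(C)(C)C)Oc2c(OC)cc(C(=O)CC(C)=O)cc2OC)ccc1OCc1ccccc1 | intermediate
18 | diethyl oxalate | CCOC(=O)C(=O)OCC | starting material
19 | ethyl 6-ArB-2,4,6-trioxohexanoate (drawn as the triketo tautomer) | COc1cc([C@@H](O[Si](C)(C)C(C)(C)C)[C@H](CO[Si](C)(C)C(C)(C)C)Oc2c(OC)cc(C(=O)CC(=O)CC(=O)C(=O)OCC)cc2OC)ccc1OCc1ccccc1 | intermediate
20 | ethyl 6-ArB-4-oxo-4H-pyran-2-carboxylate | COc1cc([C@@H](O[Si](C)(C)C(C)(C)C)[C@H](CO[Si](C)(C)C(C)(C)C)Oc2c(OC)cc(-c3cc(=O)cc(C(=O)OCC)o3)cc2OC)ccc1OCc1ccccc1 | intermediate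
21 | 6-ArB-4-oxo-4H-pyran-2-carboxylic acid | COc1cc([C@@H](O[Si](C)(C)C(C)(C)C)[C@H](CO[Si](C)(C)C(C)(C)C)Oc2c(OC)cc(-c3cc(=O)cc(C(=O)O)o3)cc2OC)ccc1OCc1ccccc1 | intermediate
22 | 6-ArB-4-oxo-4H-pyran-2-carbonyl chloride | COc1cc([C@@H](O[Si](C)(C)C(C)(C)C)[C@H](CO[Si](C)(C)C(C)(C)C)Oc2c(OC)cc(-c3cc(=O)cc(C(Cl)=O)o3)cc2OC)ccc1OCc1ccccc1 | intermediate
23 | 2-(diazoacetyl)-6-ArB-4H-pyran-4-one | COc1cc([C@@H](O[Si](C)(C)C(C)(C)C)[C@H](CO[Si](C)(C)C(C)(C)C)Oc2c(OC)cc(-c3cc(=O)cc(C(=O)C=[N+]=[N-])o3)cc2OC)ccc1OCc1ccccc1 | intermediate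
24 | 3-phenylisoxazole | c1ccc(-c2ccon2)cc1 | starting material
25 | lithium ethynolate | [Li+].[O-]C#C | intermediate
26 | (triisopropylsiloxy)acetylene | C#CO[Si](C(C)C)(C(C)C)C(C)C | intermediate
27 | 2-(2-oxoethenyl)-6-ArB-4H-pyran-4-one (ketene) | COc1cc([C@@H](O[Si](C)(C)C(C)(C)C)[C@H](CO[Si](C)(C)C(C)(C)C)Oc2c(OC)cc(-c3cc(=O)cc(C=C=O)o3)cc2OC)ccc1OCc1ccccc1 | intermediate
28 | 2-{4-oxo-2-[(triisopropylsilyl)oxy]cyclobut-2-en-1-yl}-6-ArB-4H-pyran-4-one (both epimers at the ring carbon) | COc1cc([C@@H](O[Si](C)(C)C(C)(C)C)[C@H](CO[Si](C)(C)C(C)(C)C)Oc2c(OC)cc(-c3cc(=O)cc(C4C(=O)C=C4O[Si](C(C)C)(C(C)C)C(C)C)o3)cc2OC)ccc1OCc1ccccc1 | intermediate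
29 | 2-ArB-5-hydroxy-7-[(triisopropylsilyl)oxy]-4H-chromen-4-one | COc1cc([C@@H](O[Si](C)(C)C(C)(C)C)[C@H](CO[Si](C)(C)C(C)(C)C)Oc2c(OC)cc(-c3cc(=O)c4c(O)cc(O[Si](C(C)C)(C(C)C)C(C)C)cc4o3)cc2OC)ccc1OCc1ccccc1 | intermediate
30 | 2-[4-({(1R,2S)-1-[4-(benzyloxy)-3-methoxyphenyl]-1,3-dihydroxypropan-2-yl}oxy)-3,5-dimethoxyphenyl]-5,7-dihydroxy-4H-chromen-4-one | COc1cc([C@@H](O)[C@H](CO)Oc2c(OC)cc(-c3cc(=O)c4c(O)cc(O)cc4o3)cc2OC)ccc1OCc1ccccc1 | intermediate
31 | (2S,3R)-3-[4-(benzyloxy)-3-methoxyphenyl]-2-[4-(5,7-dihydroxy-4-oxo-4H-chromen-2-yl)-2,6-dimethoxyphenoxy]-3-hydroxypropyl acetate | COc1cc([C@@H](O)[C@H](COC(C)=O)Oc2c(OC)cc(-c3cc(=O)c4c(O)cc(O)cc4o3)cc2OC)ccc1OCc1ccccc1 | intermediate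
32 | (2S,3R)-2-[4-(5,7-dihydroxy-4-oxo-4H-chromen-2-yl)-2,6-dimethoxyphenoxy]-3-hydroxy-3-(4-hydroxy-3-methoxyphenyl)propyl acetate | COc1cc([C@@H](O)[C@H](COC(C)=O)Oc2c(OC)cc(-c3cc(=O)c4c(O)cc(O)cc4o3)cc2OC)ccc1O | target

**Step count and risks**

Total: 18 steps. Longest linear sequence: 17 steps (steps 1–13 and 15–18, from 1 to 32); step 14 is a one-step side branch.

Steps most likely to fail:

1. Step 15 (ring A benzannulation).
 - What may go wrong: the pyranone, and later the flavone, may compete for the light, so that the diazo ketone is consumed slowly or the pyranone photoisomerises. The ketene may be lost to dimerisation before the alkyne captures it. The cyclobutenone may not open and close cleanly on heating, and silyl transfer may blur the product.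
 - Fallback (Claisen-type flavone synthesis, ring A from a phloroglucinol unit): it sets out from 14 and returns at 30. Bromine–lithium exchange on 14 (n-BuLi, −78 °C) and carboxylation with CO2 should give the benzoic acid F1. The α-chloroenamine of step 13 converts it into the acid chloride F2. C-acylation of the lithium polyanion of commercial 2',4',6'-trihydroxyacetophenone (LiN(SiMe3)2, 4 equiv, THF, −78 °C → rt) with F2 gives the 1-(2,4,6-trihydroxyphenyl)-1,3-diketone F3. Mild acid cyclodehydration (AcOH, 60 °C) closes the pyranone onto the ortho phenol to give the 5,7-dihydroxyflavone F4, still carrying the two silyl ethers. Buffered TBAF as in step 16 then gives 30; any silyl loss during the cyclodehydration is immaterial.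

2. Step 6 (Mitsunobu inversion at C7'').
 - What may go wrong: ionisation of the electron-rich benzylic alkoxyphosphonium ion would give partial retention or elimination to an enol ether. Crowding by the neighbouring aryloxy group may slow the displacement.
 - Fallback (oxidation and chelation-controlled reduction in place of displacement): it sets out from 11 and returns at 13. Dess–Martin oxidation of 11 (buffered with NaHCO3) gives the aryl ketone F5, whose C8'' centre is kept by avoiding base. Reduction with Zn(BH4)2 in Et2O at −30 °C should pass through the five-membered chelate between the carbonyl and the aryloxy oxygen, with hydride delivered from the side of the C8'' hydrogen, and give the erythro alcohol 13.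

3. Step 11 (oxalylation and cyclodehydration to the pyranone).
 - What may go wrong: acylation of the dianion on oxygen or at the internal carbon; chlorination of an enol without ring closure; attack of the activating reagent on the α-keto ester.
 - Fallback (ring closure by conjugate addition instead of dehydration): it sets out from 14 and returns at 20. Sonogashira coupling of 14 with but-3-yn-2-ol (Pd(PPh3)4, CuI, Et3N, 70 °C) gives the propargylic alcohol F6. MnO2 oxidises it to the ynone F7. Claisen condensation of the methyl ketone enolate (LiN(SiMe3)2, THF, −78 °C) with diethyl oxalate gives the alkynyl diketo ester F8. Its enol oxygen adds 6-endo to the ynone (catalytic Et3N or AgOTf), which gives pyranone ester 20 without any dehydrating agent.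

**Further compounds**

F1 | step 15 | 4-({(1R,2S)-1-[4-(benzyloxy)-3-methoxyphenyl]-1,3-bis[(tert-butyldimethylsilyl)oxy]propan-2-yl}oxy)-3,5-dimethoxybenzoic acid | COc1cc([C@@H](O[Si](C)(C)C(C)(C)C)[C@H](CO[Si](C)(C)C(C)(C)C)Oc2c(OC)cc(C(=O)O)cc2OC)ccc1OCc1ccccc1
F2 | step 15 | ArB carbonyl chloride | COc1cc([C@@H](O[Si](C)(C)C(C)(C)C)[C@H](CO[Si](C)(C)C(C)(C)C)Oc2c(OC)cc(C(Cl)=O)cc2OC)ccc1OCc1ccccc1
F3 | step 15 | 1-ArB-3-(2,4,6-trihydroxyphenyl)propane-1,3-dione | COc1cc([C@@H](O[Si](C)(C)C(C)(C)C)[C@H](CO[Si](C)(C)C(C)(C)C)Oc2c(OC)cc(C(=O)CC(=O)c3c(O)cc(O)cc3O)cc2OC)ccc1OCc1ccccc1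
F4 | step 15 | 2-ArB-5,7-dihydroxy-4H-chromen-4-one | COc1cc([C@@H](O[Si](C)(C)C(C)(C)C)[C@H](CO[Si](C)(C)C(C)(C)C)Oc2c(OC)cc(-c3cc(=O)c4c(O)cc(O)cc4o3)cc2OC)ccc1OCc1ccccc1
F5 | step 6 | (2S)-1-[4-(benzyloxy)-3-methoxyphenyl]-2-(4-bromo-2,6-dimethoxyphenoxy)-3-[(tert-butyldimethylsilyl)oxy]propan-1-one | COc1cc(C(=O)[C@H](CO[Si](C)(C)C(C)(C)C)Oc2c(OC)cc(Br)cc2OC)ccc1OCc1ccccc1
F6 | step 11 | 4-ArB-but-3-yn-2-ol (either configuration at the carbinol) | COc1cc([C@@H](O[Si](C)(C)C(C)(C)C)[C@H](CO[Si](C)(C)C(C)(C)C)Oc2c(OC)cc(C#CC(C)O)cc2OC)ccc1OCc1ccccc1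
F7 | step 11 | 4-ArB-but-3-yn-2-one | COc1cc([C@@H](O[Si](C)(C)C(C)(C)C)[C@H](CO[Si](C)(C)C(C)(C)C)Oc2c(OC)cc(C#CC(C)=O)cc2OC)ccc1OCc1ccccc1
F8 | step 11 | ethyl 6-ArB-2,4-dioxohex-5-ynoate | COc1cc([C@@H](O[Si](C)(C)C(C)(C)C)[C@H](CO[Si](C)(C)C(C)(C)C)Oc2c(OC)cc(C#CC(=O)CC(=O)C(=O)OCC)cc2OC)ccc1OCc1ccccc1
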